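## Retrosynthetic overview

1. Target 31 ⇐ desilylation and face-selective C1=C10 epoxidation (oxirane ring formed last) of the ten-membered trienolide 29.
2. 29 ⇐ C3–C4 ring closure of iodo-aldehyde 27 by CrCl2/NiCl2 vinyl iodide–aldehyde coupling (ten-membered ring formed second, onto the finished lactone).
3. 27 ⇐ 22 (C8 unmasking, CBS reduction, isobutyrylation, C3 oxidation); 22 ⇐ key C7–C8 bond: lithiated dithiane 16 (C8 acyl anion equivalent) adds 1,4 to butenolide 9, and the enolate is trapped with CH2=NMe2+ (C13).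
4. 9 (lactone ring formed first, by RCM) ⇐ acrolein + silyl propargyl ether 1: asymmetric alkynylation (C6), directed trans-hydroalumination/iodination (Z-iodoalkene), acrylate RCM.
5. 16 ⇐ 1,3-dithiane + allylic bromide 13, from 4-methylpent-3-en-1-ol (E-selective SeO2 oxidation fixes the 1(10)-alkene geometry).

Assumptions: germacranolide numbering is used (C12 lactone carbonyl, lactone O on C6, C7 ring fusion, C8 ester carbon, C1/C10 oxirane, C14 methyl, C3 carbinol, C4=C5, C15 hydroxymethyl, C13 exocyclic methylene), which makes the target (1R,3S,4Z,6R,7R,8R,10R); in step 1 the (R,R)-ProPhenol catalyst is taken to deliver the alkyne to the Re face of acrolein, and the (S,S)-ligand is used instead, with nothing else changed, if the sense is the opposite.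

## Route

Step 1
Reactants: 1 tert-butyldimethyl(prop-2-yn-1-yloxy)silane; 2 acrolein
Product: 4 (3S)-6-(tert-butyldimethylsilyloxy)hex-1-en-4-yn-3-ol, via methylzinc alkynylide 3 (not isolated)
Conditions: ZnMe2 (3 equiv), (R,R)-ProPhenol (10 mol %), Ph3P=O (20 mol %), toluene, 0 °C; then 2, 4 °C; aq. NH4Cl
Reagents that add atoms: none
Why: Zn-ProPhenol catalysed asymmetric alkynylation of an enal (Trost alkynylation), in which the alkynylzinc 3 is delivered inside the chiral dinuclear zinc pocket to the Re face of acrolein and sets C6 as (3S)-4.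

Step 2
Reactants: 4 (3S)-6-(tert-butyldimethylsilyloxy)hex-1-en-4-yn-3-ol
Product: 6 (3S,4Z)-6-(tert-butyldimethylsilyloxy)-5-iodohexa-1,4-dien-3-ol, via cyclic vinylalanate 5 (not isolated)
Conditions: NaAlH2(OCH2CH2OMe)2, THF, 0 °C; then I2, THF, −78 °C
Reagents that add atoms: iodine, II
Why: Hydroxyl-directed trans-hydroalumination of the propargylic alcohol (hydride to C5, aluminium to C4 in the five-membered alanate 5) followed by iododealumination with retention gives only the Z-iodoalkene with iodine cis to C6, the temperature being held at or below 0 °C to suppress loss of silanolate to an allene.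

Step 3
Reactants: 6 (3S,4Z)-6-(tert-butyldimethylsilyloxy)-5-iodohexa-1,4-dien-3-ol; 7 acryloyl chloride
Product: 8 (3S,4Z)-6-(tert-butyldimethylsilyloxy)-5-iodohexa-1,4-dien-3-yl prop-2-enoate
Conditions: iPr2NEt, CH2Cl2, −78 → 0 °C
Reagents that add atoms: none
Why: Simple O-acylation (esterification) of the secondary alcohol, which touches no stereocentre.

Step 4
Reactants: 8 (3S,4Z)-6-(tert-butyldimethylsilyloxy)-5-iodohexa-1,4-dien-3-yl prop-2-enoate
Product: 9 (5S)-5-[(1Z)-3-(tert-butyldimethylsilyloxy)-2-iodoprop-1-en-1-yl]furan-2(5H)-one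
Conditions: second-generation Grubbs catalyst RuCl2(=CHPh)(H2IMes)(PCy3) (5 mol %), CH2Cl2, 40 °C, 5 mM
Reagents that add atoms: none
Why: Ring-closing metathesis of the allyl acrylate gives the butenolide (lactone ring), the trisubstituted iodoalkene being metathesis-inert and C6 untouched.

Step 5
Reactants: 10 4-methylpent-3-en-1-ol
Product: 11 1-methoxy-4-{[(4-methylpent-3-en-1-yl)oxy]methyl}benzene
Conditions: NaH, 4-methoxybenzyl chloride, Bu4NI (cat.), THF/DMF, 0 °C → rt
Reagents that add atoms: 4-methoxybenzyl chloride, COc1ccc(CCl)cc1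
Why: Williamson etherification protects the future C3 oxygen as a PMB ether that survives organolithium chemistry and is removed oxidatively later.

Step 6
Reactants: 11 1-methoxy-4-{[(4-methylpent-3-en-1-yl)oxy]methyl}benzene
Product: 12 (2E)-5-[(4-methoxybenzyl)oxy]-2-methylpent-2-en-1-ol
Conditions: SeO2 (0.4 equiv), tBuOOH (3 equiv), salicylic acid (10 mol %), CH2Cl2, rt
Reagents that add atoms: tert-butyl hydroperoxide, CC(C)(C)OO (its oxygen is relayed by the catalytic SeO2, O=[Se]=O)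
Why: Sharpless SeO2/tBuOOH allylic oxidation (ene reaction then [2,3]-shift) is selective for the E-methyl group of a trisubstituted alkene and gives the E-allylic alcohol that fixes the later 1(10)-E geometry.

Step 7
Reactants: 12 (2E)-5-[(4-methoxybenzyl)oxy]-2-methylpent-2-en-1-ol
Product: 13 1-({[(3E)-5-bromo-4-methylpent-3-en-1-yl]oxy}methyl)-4-methoxybenzene
Conditions: CBr4, PPh3, CH2Cl2, 0 °C
Reagents that add atoms: carbon tetrabromide, BrC(Br)(Br)Br
Why: Appel bromination converts the primary allylic alcohol into the bromide at 0 °C without allylic transposition or loss of alkene geometry.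

Step 8
Reactants: 14 1,3-dithiane; 13 1-({[(3E)-5-bromo-4-methylpent-3-en-1-yl]oxy}methyl)-4-methoxybenzene
Product: 16 2-[(2E)-5-[(4-methoxybenzyl)oxy]-2-methylpent-2-en-1-yl]-1,3-dithiane, via 2-lithio-1,3-dithiane 15 (not isolated)
Conditions: nBuLi, THF, −30 °C; then 13, −78 → 0 °C
Reagents that add atoms: none
Why: Corey–Seebach alkylation, a direct SN2 displacement of the primary allylic bromide by the dithiane anion, installs C8 at the masked-carbonyl level.

Step 9
Reactants: 16 2-[(2E)-5-[(4-methoxybenzyl)oxy]-2-methylpent-2-en-1-yl]-1,3-dithiane; 9 (5S)-5-[(1Z)-3-(tert-butyldimethylsilyloxy)-2-iodoprop-1-en-1-yl]furan-2(5H)-one; 17 Eschenmoser's salt (N,N-dimethylmethyleneiminium iodide)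
Product: 22 (4S,5S)-5-[(1Z)-3-(tert-butyldimethylsilyloxy)-2-iodoprop-1-en-1-yl]-4-{2-[(2E)-5-[(4-methoxybenzyl)oxy]-2-methylpent-2-en-1-yl]-1,3-dithian-2-yl}-3-methylideneoxolan-2-one, via lithiated dithiane 18 (not isolated), via lithium lactone enolate 19 (not isolated), via Mannich base 20 (not isolated), via trimethylammonium iodide 21 (not isolated)
Conditions: 16, nBuLi, THF, −25 °C; HMPA, −78 °C; then 9, −78 °C; then 17, −78 → 0 °C; then MeI, MeOH, rt; then aq. NaHCO3/CH2Cl2, rt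
Reagents that add atoms: none
Why: Corey–Seebach acyl anion equivalent in a tandem conjugate addition–Mannich trapping, in which the C8 carbanion 18 adds 1,4 (HMPA, solvent-separated ion pair) to the β-carbon C7 of 9 from the face anti to the C6 side chain (C7 set trans to C6), the enolate 19 is aminomethylated by 17, and quaternisation/E1cB elimination of 21 unveils the exocyclic methylene.

Step 10
Reactants: 22 dithiane lactone from step 9
Product: 23 (4S,5S)-5-[(1Z)-3-(tert-butyldimethylsilyloxy)-2-iodoprop-1-en-1-yl]-4-[(3E)-6-[(4-methoxybenzyl)oxy]-3-methylhex-3-enoyl]-3-methylideneoxolan-2-one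
Conditions: PhI(OCOCF3)2 (1.5 equiv), NaHCO3, MeCN/H2O 9:1, 0 °C, 10 min
Reagents that add atoms: water, O
Why: Oxidative hydrolysis of the dithioacetal by the hypervalent iodine reagent (Stork–Zhao deprotection) is complete in minutes at sulfur and leaves the alkenes, the vinyl iodide, the ethers and the trans (thermodynamic) C6/C7 relationship intact.

Step 11
Reactants: 23 C8 ketone from step 10
Product: 24 (4R,5S)-4-[(1R,3E)-1-hydroxy-6-[(4-methoxybenzyl)oxy]-3-methylhex-3-en-1-yl]-5-[(1Z)-3-(tert-butyldimethylsilyloxy)-2-iodoprop-1-en-1-yl]-3-methylideneoxolan-2-one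
Conditions: (S)-2-methyl-CBS-oxazaborolidine (0.5 equiv), catecholborane, toluene, −78 °C
Reagents that add atoms: none
Why: Corey–Bakshi–Shibata reduction, in which the branched C7 acts as the large and the C9 methylene as the small substituent so that the (S)-catalyst gives the (8R)-alcohol, reinforced by Felkin–Anh attack anti to the C7–C6 bond, while catecholborane at −78 °C leaves the unsaturated lactone alone.

Step 12
Reactants: 24 (8R)-alcohol from step 11
Product: 25 (1R,3E)-1-[(2S,3R)-2-[(1Z)-3-(tert-butyldimethylsilyloxy)-2-iodoprop-1-en-1-yl]-4-methylidene-5-oxooxolan-3-yl]-6-[(4-methoxybenzyl)oxy]-3-methylhex-3-en-1-yl 2-methylpropanoate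
Conditions: isobutyric anhydride, Et3N, DMAP (cat.), CH2Cl2, 0 °C → rt
Reagents that add atoms: isobutyric anhydride, CC(C)C(=O)OC(=O)C(C)C
Why: DMAP-catalysed acylation installs the 8-isobutyrate with retention at C8 before any other free hydroxyl is present.

Step 13
Reactants: 25 isobutyrate PMB ether from step 12
Product: 26 (1R,3E)-1-[(2S,3R)-2-[(1Z)-3-(tert-butyldimethylsilyloxy)-2-iodoprop-1-en-1-yl]-4-methylidene-5-oxooxolan-3-yl]-6-hydroxy-3-methylhex-3-en-1-yl 2-methylpropanoate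
Conditions: DDQ, CH2Cl2/pH 7 buffer 10:1, 0 °C
Reagents that add atoms: none
Why: Oxidative PMB ether cleavage (single-electron oxidation of the electron-rich benzyl ether by DDQ) frees the C3 primary alcohol while the silyl ether, ester, vinyl iodide and alkenes are inert.

Step 14
Reactants: 26 primary alcohol from step 13
Product: 27 (1R,3E)-1-[(2S,3R)-2-[(1Z)-3-(tert-butyldimethylsilyloxy)-2-iodoprop-1-en-1-yl]-4-methylidene-5-oxooxolan-3-yl]-3-methyl-6-oxohex-3-en-1-yl 2-methylpropanoate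
Conditions: Dess–Martin periodinane, CH2Cl2, 0 °C; used crude
Reagents that add atoms: none
Why: Dess–Martin oxidation gives the β,γ-unsaturated C3 aldehyde under non-basic conditions, and it is used at once so that the alkene does not move into conjugation.

Step 15
Reactants: 27 iodo-aldehyde from step 14
Product: 29 (1(10)E,3S,4Z,6R,7R,8R)-15-(tert-butyldimethylsilyloxy)-3-hydroxy-8-(isobutyryloxy)germacra-1(10),4,11(13)-trien-12,6-olide, via vinylchromium dichloride 28 (not isolated)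
Conditions: CrCl2 (10 equiv), NiCl2 (2 mol %), DMSO/THF 3:1, rt, syringe-pump addition to 2 mM
Reagents that add atoms: none
Why: Nozaki–Hiyama–Kishi reaction, in which zerovalent nickel inserts into the C4–I bond and transmetallates to the vinylchromium 28 with retention of the Z geometry, and 28 adds only to the aldehyde at high dilution to close the ten-membered ring, C3 being set by substrate control in the cyclic transition state with the 3β (3S) alcohol expected from attack on the aldehyde face turned away from the lactone.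

Step 16
Reactants: 29 macrocyclic allylic alcohol from step 15
Product: 30 (1R,3S,4Z,6R,7R,8R,10R)-15-(tert-butyldimethylsilyloxy)-1,10-epoxy-3-hydroxy-8-(isobutyryloxy)germacra-4,11(13)-dien-12,6-olide
Conditions: mCPBA (1.1 equiv), NaHCO3, CH2Cl2, −20 → 0 °C
Reagents that add atoms: 3-chloroperoxybenzoic acid, O=C(OO)c1cccc(Cl)c1
Why: Prilezhaev epoxidation, in which the electron-rich C1=C10 alkene reacts far faster than C4=C5 (three allylic oxygens) or the enoate C11=C13 and the peracid attacks its exposed outer face, guided by hydrogen bonding to the homoallylic 3β-hydroxyl, to give the trans (1R,10R)-oxirane.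

Step 17
Reactants: 30 epoxy silyl ether from step 16
Product: 31 (1R,3S,4Z,6R,7R,8R,10R)-1,10-epoxy-3,15-dihydroxy-8-(isobutyryloxy)germacra-4,11(13)-dien-12,6-olide (CNP0219050.1)
Conditions: HF·pyridine, pyridine (excess), THF, 0 °C → rt
Reagents that add atoms: none
Why: Fluoride-mediated desilylation of the primary allylic silyl ether, buffered with pyridine so that the oxirane, the ester and the α-methylene lactone survive.

## Compound list

1 | tert-butyldimethyl(prop-2-yn-1-yloxy)silane | C#CCO[Si](C)(C)C(C)(C)C | starting material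
2 | acrolein (prop-2-enal) | C=CC=O | starting material
3 | methyl[3-(tert-butyldimethylsilyloxy)prop-1-yn-1-yl]zinc | C[Zn]C#CCO[Si](C)(C)C(C)(C)C | intermediate
4 | (3S)-6-(tert-butyldimethylsilyloxy)hex-1-en-4-yn-3-ol | C=C[C@H](O)C#CCO[Si](C)(C)C(C)(C)C | intermediate
5 | sodium 2,2-bis(2-methoxyethoxy)-3-[(tert-butyldimethylsilyloxy)methyl]-5-vinyl-2,5-dihydro-1,2-oxaaluminol-2-uide (cyclic vinylalanate, Al on C4 and on the C6 oxygen) | C=C[C@@H]1O[Al-](OCCOC)(OCCOC)C(CO[Si](C)(C)C(C)(C)C)=C1.[Na+] | intermediate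
6 | (3S,4Z)-6-(tert-butyldimethylsilyloxy)-5-iodohexa-1,4-dien-3-ol | C=C[C@H](O)/C=C(/CO[Si](C)(C)C(C)(C)C)I | intermediate
7 | acryloyl chloride | C=CC(=O)Cl | starting material
8 | (3S,4Z)-6-(tert-butyldimethylsilyloxy)-5-iodohexa-1,4-dien-3-yl prop-2-enoate | C=CC(=O)O[C@@H](C=C)/C=C(/CO[Si](C)(C)C(C)(C)C)I | intermediate
9 | (5S)-5-[(1Z)-3-(tert-butyldimethylsilyloxy)-2-iodoprop-1-en-1-yl]furan-2(5H)-one | O=C1C=C[C@H](O1)/C=C(/CO[Si](C)(C)C(C)(C)C)I | intermediate
10 | 4-methylpent-3-en-1-ol | CC(C)=CCCO | starting material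
11 | 1-methoxy-4-{[(4-methylpent-3-en-1-yl)oxy]methyl}benzene | COc1ccc(COCCC=C(C)C)cc1 | intermediate
12 | (2E)-5-[(4-methoxybenzyl)oxy]-2-methylpent-2-en-1-ol | COc1ccc(COCC/C=C(\C)CO)cc1 | intermediate
13 | 1-({[(3E)-5-bromo-4-methylpent-3-en-1-yl]oxy}methyl)-4-methoxybenzene | COc1ccc(COCC/C=C(\C)CBr)cc1 | intermediate
14 | 1,3-dithiane | C1CSCSC1 | starting material
15 | 2-lithio-1,3-dithiane | [Li]C1SCCCS1 | intermediate
16 | 2-[(2E)-5-[(4-methoxybenzyl)oxy]-2-methylpent-2-en-1-yl]-1,3-dithiane | COc1ccc(COCC/C=C(\C)CC2SCCCS2)cc1 | intermediate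
17 | Eschenmoser's salt (N,N-dimethylmethyleneiminium iodide) | C=[N+](C)C.[I-] | starting material
18 | 2-lithio-2-[(2E)-5-[(4-methoxybenzyl)oxy]-2-methylpent-2-en-1-yl]-1,3-dithiane | COc1ccc(COCC/C=C(\C)CC2([Li])SCCCS2)cc1 | intermediate
19 | lithium (4S,5S)-5-[(1Z)-3-(tert-butyldimethylsilyloxy)-2-iodoprop-1-en-1-yl]-4-{2-[(2E)-5-[(4-methoxybenzyl)oxy]-2-methylpent-2-en-1-yl]-1,3-dithian-2-yl}-4,5-dihydrofuran-2-olate | [Li+].[O-]C1=C[C@H](C2(C/C(C)=C/CCOCc3ccc(OC)cc3)SCCCS2)[C@@H](/C=C(/CO[Si](C)(C)C(C)(C)C)I)O1 | intermediate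
20 | 3-[(dimethylamino)methyl] Mannich base of 22 (3,4-trans; C11 configuration inconsequential) | CN(C)C[C@@H]1C(=O)O[C@H](/C=C(/CO[Si](C)(C)C(C)(C)C)I)[C@H]1C2(C/C(C)=C/CCOCc3ccc(OC)cc3)SCCCS2 | intermediate
21 | trimethylammonium iodide of 20 | C[N+](C)(C)C[C@@H]1C(=O)O[C@H](/C=C(/CO[Si](C)(C)C(C)(C)C)I)[C@H]1C2(C/C(C)=C/CCOCc3ccc(OC)cc3)SCCCS2.[I-] | intermediate
22 | (4S,5S)-5-[(1Z)-3-(tert-butyldimethylsilyloxy)-2-iodoprop-1-en-1-yl]-4-{2-[(2E)-5-[(4-methoxybenzyl)oxy]-2-methylpent-2-en-1-yl]-1,3-dithian-2-yl}-3-methylideneoxolan-2-one | C=C1C(=O)O[C@H](/C=C(/CO[Si](C)(C)C(C)(C)C)I)[C@H]1C2(C/C(C)=C/CCOCc3ccc(OC)cc3)SCCCS2 | intermediate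
23 | (4S,5S)-5-[(1Z)-3-(tert-butyldimethylsilyloxy)-2-iodoprop-1-en-1-yl]-4-[(3E)-6-[(4-methoxybenzyl)oxy]-3-methylhex-3-enoyl]-3-methylideneoxolan-2-one | C=C1C(=O)O[C@H](/C=C(/CO[Si](C)(C)C(C)(C)C)I)[C@H]1C(=O)C/C(C)=C/CCOCc2ccc(OC)cc2 | intermediate
24 | (4R,5S)-4-[(1R,3E)-1-hydroxy-6-[(4-methoxybenzyl)oxy]-3-methylhex-3-en-1-yl]-5-[(1Z)-3-(tert-butyldimethylsilyloxy)-2-iodoprop-1-en-1-yl]-3-methylideneoxolan-2-one | C=C1C(=O)O[C@H](/C=C(/CO[Si](C)(C)C(C)(C)C)I)[C@H]1[C@H](O)C/C(C)=C/CCOCc2ccc(OC)cc2 | intermediate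
25 | (1R,3E)-1-[(2S,3R)-2-[(1Z)-3-(tert-butyldimethylsilyloxy)-2-iodoprop-1-en-1-yl]-4-methylidene-5-oxooxolan-3-yl]-6-[(4-methoxybenzyl)oxy]-3-methylhex-3-en-1-yl 2-methylpropanoate | C=C1C(=O)O[C@H](/C=C(/CO[Si](C)(C)C(C)(C)C)I)[C@H]1[C@H](OC(=O)C(C)C)C/C(C)=C/CCOCc2ccc(OC)cc2 | intermediate
26 | (1R,3E)-1-[(2S,3R)-2-[(1Z)-3-(tert-butyldimethylsilyloxy)-2-iodoprop-1-en-1-yl]-4-methylidene-5-oxooxolan-3-yl]-6-hydroxy-3-methylhex-3-en-1-yl 2-methylpropanoate | C=C1C(=O)O[C@H](/C=C(/CO[Si](C)(C)C(C)(C)C)I)[C@H]1[C@H](OC(=O)C(C)C)C/C(C)=C/CCO | intermediate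
27 | (1R,3E)-1-[(2S,3R)-2-[(1Z)-3-(tert-butyldimethylsilyloxy)-2-iodoprop-1-en-1-yl]-4-methylidene-5-oxooxolan-3-yl]-3-methyl-6-oxohex-3-en-1-yl 2-methylpropanoate | C=C1C(=O)O[C@H](/C=C(/CO[Si](C)(C)C(C)(C)C)I)[C@H]1[C@H](OC(=O)C(C)C)C/C(C)=C/CC=O | intermediate
28 | vinylchromium dichloride of 27 (CrCl2 in place of iodine at C4, Z geometry retained) | C=C1C(=O)O[C@H](/C=C(/CO[Si](C)(C)C(C)(C)C)[Cr](Cl)Cl)[C@H]1[C@H](OC(=O)C(C)C)C/C(C)=C/CC=O | intermediate
29 | (1(10)E,3S,4Z,6R,7R,8R)-15-(tert-butyldimethylsilyloxy)-3-hydroxy-8-(isobutyryloxy)germacra-1(10),4,11(13)-trien-12,6-olide | C=C1C(=O)O[C@@H]2/C=C(/CO[Si](C)(C)C(C)(C)C)[C@@H](O)C/C=C(\C)C[C@@H](OC(=O)C(C)C)[C@@H]12 | intermediate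
30 | (1R,3S,4Z,6R,7R,8R,10R)-15-(tert-butyldimethylsilyloxy)-1,10-epoxy-3-hydroxy-8-(isobutyryloxy)germacra-4,11(13)-dien-12,6-olide | C=C1C(=O)O[C@@H]2/C=C(/CO[Si](C)(C)C(C)(C)C)[C@@H](O)C[C@H]3O[C@]3(C)C[C@@H](OC(=O)C(C)C)[C@@H]12 | intermediate
31 | (1R,3S,4Z,6R,7R,8R,10R)-1,10-epoxy-3,15-dihydroxy-8-(isobutyryloxy)germacra-4,11(13)-dien-12,6-olide (CNP0219050.1) | C=C1C(=O)O[C@@H]2/C=C(/CO)[C@@H](O)C[C@H]3O[C@]3(C)C[C@@H](OC(=O)C(C)C)[C@@H]12 | target

## Step count and risks

Total step count: 17.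
Longest linear sequence: 13 steps (steps 1–4 then 9–17; steps 5–8 then 9–17 is equally long).

The three steps most likely to fail:

Step 9. The strongly basic carbanion 18 may deprotonate the doubly allylic C6–H of 9 (2-oxyfuran formation and loss of the C6 configuration), dehydroiodinate the iodoalkene, or add 1,2. The fallback delivers the same C8 synthon as a neutral nucleophilic radical. It sets out from 16: lithiation and quenching with CO2 give 2-[(2E)-5-[(4-methoxybenzyl)oxy]-2-methylpent-2-en-1-yl]-1,3-dithiane-2-carboxylic acid F1. Blue-light irradiation with [Ir(dF(CF3)ppy)2(dtbbpy)]PF6 and K2HPO4 in DMSO decarboxylates it to the dithianyl radical, which adds to the β-carbon of 9 anti to the C6 side chain. This gives the saturated trans-lactone (4S,5S)-5-[(1Z)-3-(tert-butyldimethylsilyloxy)-2-iodoprop-1-en-1-yl]-4-{2-[(2E)-5-[(4-methoxybenzyl)oxy]-2-methylpent-2-en-1-yl]-1,3-dithian-2-yl}oxolan-2-one F2. LiN(SiMe3)2 in THF at −78 °C then converts it into the lithium enolate 19, where the route is rejoined (17, MeI, NaHCO3 to 22).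

Step 11. The CBS catalyst must distinguish a branched from an unbranched alkyl group on a ketone that is also a base-sensitive β-acyloxy ketone, so the C8 ratio may be poor or reversed. The fallback sets C8 by an invertive esterification instead of by the hydride. It sets out from 23: reduction with the enantiomeric (R)-catalyst (or collection of the minor epimer) gives the (8S)-alcohol, the C8 epimer of 24 F3. Mitsunobu esterification with isobutyric acid (PPh3, DIAD, toluene, 0 °C) installs the isobutyrate with inversion and returns at 25, so both C8 epimers converge.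

Step 15. The ten-membered ring closure is precedented in type, but the C3 configuration rests on substrate control alone and may come out as the 3α epimer or as a mixture. The fallback sets C3 after the ring is closed, under reagent control. It sets out from 27: the same CrCl2/NiCl2 closure gives the (3R)-alcohol, the C3 epimer of 29 F4 (or the epimer mixture). Dess–Martin periodinane oxidises it to the macrocyclic cross-conjugated 3-ketone, (1(10)E,4Z,6R,7R,8R)-15-(tert-butyldimethylsilyloxy)-8-(isobutyryloxy)-3-oxogermacra-1(10),4,11(13)-trien-12,6-olide F5. Reduction with (R)-2-methyl-CBS-oxazaborolidine/catecholborane (alkenyl C4 as the large group) returns at 29.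

## Further compounds

F1 | step 9 | 2-[(2E)-5-[(4-methoxybenzyl)oxy]-2-methylpent-2-en-1-yl]-1,3-dithiane-2-carboxylic acid | COc1ccc(COCC/C=C(\C)CC2(C(=O)O)SCCCS2)cc1
F2 | step 9 | (4S,5S)-5-[(1Z)-3-(tert-butyldimethylsilyloxy)-2-iodoprop-1-en-1-yl]-4-{2-[(2E)-5-[(4-methoxybenzyl)oxy]-2-methylpent-2-en-1-yl]-1,3-dithian-2-yl}oxolan-2-one | O=C1C[C@H](C2(C/C(C)=C/CCOCc3ccc(OC)cc3)SCCCS2)[C@@H](/C=C(/CO[Si](C)(C)C(C)(C)C)I)O1
F3 | step 11 | (4R,5S)-4-[(1S,3E)-1-hydroxy-6-[(4-methoxybenzyl)oxy]-3-methylhex-3-en-1-yl]-5-[(1Z)-3-(tert-butyldimethylsilyloxy)-2-iodoprop-1-en-1-yl]-3-methylideneoxolan-2-one (C8 epimer of 24) | C=C1C(=O)O[C@H](/C=C(/CO[Si](C)(C)C(C)(C)C)I)[C@H]1[C@@H](O)C/C(C)=C/CCOCc2ccc(OC)cc2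
F4 | step 15 | (1(10)E,3R,4Z,6R,7R,8R)-15-(tert-butyldimethylsilyloxy)-3-hydroxy-8-(isobutyryloxy)germacra-1(10),4,11(13)-trien-12,6-olide (C3 epimer of 29) | C=C1C(=O)O[C@@H]2/C=C(/CO[Si](C)(C)C(C)(C)C)[C@H](O)C/C=C(\C)C[C@@H](OC(=O)C(C)C)[C@@H]12
F5 | step 15 | (1(10)E,4Z,6R,7R,8R)-15-(tert-butyldimethylsilyloxy)-8-(isobutyryloxy)-3-oxogermacra-1(10),4,11(13)-trien-12,6-olide | C=C1C(=O)O[C@@H]2/C=C(/CO[Si](C)(C)C(C)(C)C)C(=O)C/C=C(\C)C[C@@H](OC(=O)C(C)C)[C@@H]12
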